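Remark: the SMILES is read as a labdane of the normal series, (4S,5R,8R,9R,10S), with the acyloxymethyl group on C4 axial (C19) and the 8‑hydroxyl equatorial (8α). (E)‑Geranylacetone free of its Z isomer is assumed to be a commercial material. Labdane numbering is used for all ring compounds.

## Structural features

The target 22 is a trans‑fused decalin (ring A = C1–C5, C10; ring B = C5–C10) with five contiguous stereocentres, C4–C5–C10–C9–C8. C4 and C10 are all‑carbon quaternary centres and C8 is a tertiary carbinol; the angular methyl C20, the oxidised carbon C19 on C4 and the methyl C17 on C8 are all axial on the β face, while the 8‑OH, the methyl C18 and the C11 side chain on C9 are equatorial. C9 carries CH2CH2–C13(=C16H2)–C14H=C15H2, a 2‑substituted buta‑1,3‑diene that dimerises, polymerises and readily adds radicals, electrophiles and peracids. O19 is acylated by (E)‑4‑methoxycinnamic acid, a base‑labile Michael acceptor, and the free tertiary 8‑OH can eliminate or close onto C13 under acid. The real difficulty is the C4–C5–C10–C9 array with its two quaternary carbons, and within it the distinction of the two one‑carbon groups on C4: the oxidised one must be the axial one, which neither the commercial gem‑dimethyl labdanes and drimanes nor the usual proton‑ or epoxide‑started cyclisations provide. The key step exploits two features. First, C4, with its oxidised carbon C19 and a temporary carbonyl at C3, is the α‑carbon of a β‑keto ester and can become a planar electrophilic radical that bonds to C5. Second, C8 with its OH and C17 is a masked 8(17)‑methylene, the natural end of a radical cascade that divalent copper terminates after the C10 radical has bonded to C9. In one sentence, rings A and B are closed together by a Mn(OAc)3/Cu(OAc)2 oxidative radical bicyclisation of an open‑chain α‑methyl β‑keto ester that bears a chiral ester group; this does not describe the plan drawn first, which would elaborate a bought decalin or lactone of the labdane family.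

## Logic of the disconnections

22 ⇒ 20 + 21. The O19–acyl bond is cut. The cinnamate is the only base‑ and nucleophile‑sensitive group and is therefore put on last. This leaves a diol in which only the primary O19–H can be acylated beside the tertiary O8–H. The forward step must be a mild acylation that leaves the diene alone.

20 ⇒ 19. The two methylene carbons C15 and C16 are cut off as ethylene, leaving a C13≡C14 terminal alkyne. The reactive diene is thereby absent from all earlier steps and is replaced by a group inert to peracid and hydride. The forward step must be a cross enyne metathesis that tolerates two free hydroxyls.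

19 ⇒ 18. The C14–H bond is exchanged for C14–Si. The silyl cap hides the acidic alkyne hydrogen from strong base and from divalent copper earlier in the route. Its removal must not touch the diol.

18 ⇒ 17. One C17–H bond and the two C19–H bonds are cut. The equatorial 8‑OH with its axial methyl comes from a spiro‑epoxide opened at its CH2, and the C19 alcohol comes from the ester. One hydride reagent does both and releases 8. The demand is hydride attack at C17 only, so that the C8–O bond and its configuration are kept.

17 ⇒ 16. The two epoxide C–O bonds are cut to the 8(17)‑methylene. The gain is that C8 need not be set in the ring‑forming step. The demand is attack of the oxidant on the α face, opposite the axial C20.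

16 ⇒ 14 ⇒ 13. The two C3–H bonds are exchanged for the C3 carbonyl. This carbonyl exists only to make C4 a radical precursor, and its removal costs two steps. The demand is a deoxygenation that spares the ester, the methylene and the silylalkyne.

13 ⇒ 12 (key). The C4–C5 and C9–C10 bonds are cut and one C17–H is restored. Both rings open to an acyclic chain with two E trisubstituted alkenes, and four stereocentres (C4, C5, C9, C10) are exchanged for the single chiral ester group. The forward step must close both rings 6‑endo, place the ester axial on C4, give a trans ring fusion and end in the exocyclic alkene.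

12 ⇒ 7 + 10 (through 11). The C1–C2 bond is cut between an allylic bromide and the terminal carbon of a keto ester dianion. This splits the chain into a C13 piece and a C5 piece that carries the auxiliary. The demand is alkylation at the terminal carbon only, without loss of alkene geometry.

7 ⇒ 6 ⇒ 5. The C1–Br and C1–O bonds are cut back to the E‑methyl of a terminal isopropylidene group. The demand is oxidation of the terminal alkene's E‑methyl in preference to the allylic positions of the inner alkene.

5 ⇒ 1. The C13≡C14–Si unit is traced back to the methyl ketone of 1, which supplies C1, C5–C14, C17 and C20 with the inner E alkene already in place. The demand is enolisation toward the methyl group.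

10 ⇒ 8 + 9. The ester C–O bond is cut. 9 supplies C2, C3, C4, C18 and C19, and 8 is the bought source of chirality.

## Other disconnections considered

Alternative 1: the plan that comes to mind first keeps rings A and B and the centres C5, C8, C9 and C10 of commercial (+)‑sclareolide A1. It cuts only a C19–H bond and the C12–C13 bond. The forward key step would be hydroxylation of the axial methyl on C4 to 19‑hydroxysclareolide A2, followed by lactone opening and chain extension. No functional group of A1 lies within reach of C19, since the lactone sits on ring B. A handle introduced at C3 would be expected to steer a directed C–H oxidation to the equatorial methyl C18, and undirected oxidants should prefer the ring A methylene groups. The four bought stereocentres therefore leave the hardest one, C4, unsolved, whereas the chosen plan sets C4 in the ring‑forming step.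

Alternative 2: the same bonds, C4–C5 and C9–C10, could be formed by a cationic, epoxide‑started bicyclisation of the epoxy polyene A3 to the 3β‑hydroxy bicycle A4. In a concerted cationic closure the C4 configuration is read from the alkene geometry, and the substituent cis to the chain becomes axial. A3 must therefore come from a Z trisubstituted allylic alcohol. Allylic oxidation of an isopropylidene terminus gives the E isomer instead, and Z alcohols are the slow and less selective substrate class for Ti(Oi‑Pr)4/tartrate epoxidation. The alkoxymethyl group also withdraws electron density from C4 and should slow ionisation at that carbon. The 3‑OH of A4 costs as many steps to delete as the ketone of 13. Finally, an epoxide‑started polyene cyclisation is the textbook plan. In the chosen plan the C4 configuration comes from the conformation of a planar radical, so the easily made E precursor is the right one.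

Alternative 3: an intramolecular Diels–Alder reaction of triene A5 would close ring A through C5–C10 and C3–C4 and give cycloadduct A6, setting C4, C5 and C10 at once. C8 and C9 would be set beforehand by asymmetric epoxidation of a geraniol‑type alcohol and epoxide opening at C9. A trans ring fusion with an axial ester requires the Z dienophile to react with both tether and ester exo. The diene terminus C10 carries an inside methyl that destabilises the s‑cis conformer. The trans transition state also develops the 1,3‑diaxial C17/C20 contact. Each factor favours the cis‑fused product or no reaction. The acyclic precursor, with two stereocentres and three defined alkenes, would take more steps than 12, and ring A would still need hydrogenation.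

Key step: step 6

## Route

Step 1
Reactants: 1 (5E)-6,10-dimethylundeca-5,9-dien-2-one [(E)-geranylacetone]
Product: 5 [(5E)-6,10-dimethylundeca-5,9-dien-1-yn-1-yl]trimethylsilane, via lithium enolate 2 (not isolated), via enol phosphate 3 (not isolated), via lithium acetylide 4 (not isolated)
Conditions: LiN(i-Pr)2 (1.05 equiv), THF, −78 °C; ClP(O)(OEt)2, −78 °C to rt; LiN(i-Pr)2 (2.3 equiv), −78 °C to rt; Me3SiCl, −78 °C to rt
Reagents that add atoms: chlorotrimethylsilane, C[Si](C)(C)Cl; diethyl chlorophosphate, CCOP(=O)(Cl)OCC (its atoms stay only in 3)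
Why: Kinetic deprotonation of the methyl ketone at CH3, O‑phosphorylation and double elimination of the enol phosphate give the terminal acetylide (methyl ketone to alkyne conversion through an enol phosphate), which is silylated in the same flask; no stereocentre is formed and the E alkene is untouched.

Step 2
Reactants: 5 [(5E)-6,10-dimethylundeca-5,9-dien-1-yn-1-yl]trimethylsilane
Product: 6 (2E,6E)-2,6-dimethyl-11-(trimethylsilyl)undeca-2,6-dien-10-yn-1-ol
Conditions: SeO2 (0.3 equiv), t-BuOOH (3 equiv), salicylic acid (0.1 equiv), CH2Cl2, 0 °C to rt, stopped at partial conversion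
Reagents that add atoms: tert-butyl hydroperoxide, CC(C)(C)OO (oxygen relayed by catalytic SeO2, O=[Se]=O)
Why: Catalytic SeO2 allylic oxidation (ene reaction, then [2,3]-sigmatropic shift) attacks the most accessible, terminal trisubstituted alkene at its E‑methyl and returns the E allylic alcohol; recovered 5 is recycled.

Step 3
Reactants: 6 (2E,6E)-2,6-dimethyl-11-(trimethylsilyl)undeca-2,6-dien-10-yn-1-ol
Product: 7 [(5E,9E)-11-bromo-6,10-dimethylundeca-5,9-dien-1-yn-1-yl]trimethylsilane
Conditions: CBr4, PPh3, CH2Cl2, 0 °C
Reagents that add atoms: carbon tetrabromide, BrC(Br)(Br)Br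
Why: Appel bromination: SN2 displacement of the alkoxyphosphonium at the primary allylic carbon at low temperature, without allylic transposition or loss of E geometry.

Step 4
Reactants: 8 (1R,2S,5R)-5-methyl-2-(2-phenylpropan-2-yl)cyclohexan-1-ol [(−)-8-phenylmenthol]; 9 ethyl 2-methyl-3-oxobutanoate
Product: 10 (1R,2S,5R)-5-methyl-2-(2-phenylpropan-2-yl)cyclohexyl 2-methyl-3-oxobutanoate
Conditions: DMAP (0.2 equiv), toluene, reflux, 4 Å sieves (removal of EtOH)
Reagents that add atoms: none
Why: DMAP‑catalysed transesterification of a β‑keto ester, which runs through the acylketene because one α‑hydrogen is present, driven by removal of ethanol; the carbinol centre of 8 is not involved.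

Step 5
Reactants: 10 (1R,2S,5R)-5-methyl-2-(2-phenylpropan-2-yl)cyclohexyl 2-methyl-3-oxobutanoate; 7 [(5E,9E)-11-bromo-6,10-dimethylundeca-5,9-dien-1-yn-1-yl]trimethylsilane
Product: 12 (1R,2S,5R)-8-phenylmenthyl (6E,10E)-2,6,10-trimethyl-3-oxo-15-(trimethylsilyl)pentadeca-6,10-dien-14-ynoate, via dianion 11 (not isolated)
Conditions: NaH (1.1 equiv), THF, 0 °C; n-BuLi (1.05 equiv), 0 °C; then 7, 0 °C; aq. NH4Cl
Reagents that add atoms: none
Why: γ‑Alkylation of a β‑keto ester dianion: the more basic terminal carbanion attacks the primary allylic bromide by SN2 with retention of alkene geometry; the α‑centre is an epimer mixture that is erased in step 6.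

Step 6
Reactants: 12 (1R,2S,5R)-8-phenylmenthyl (6E,10E)-2,6,10-trimethyl-3-oxo-15-(trimethylsilyl)pentadeca-6,10-dien-14-ynoate
Product: 13 (1R,2S,5R)-8-phenylmenthyl (4R,5R,9S,10R)-3-oxo-14-(trimethylsilyl)-15,16-dinorlabd-8(17)-en-13-yn-19-oate (4α-methyl; 4β-ester carbon C19; 5α-H; 9α-H; 10β-methyl; C9 chain = CH2CH2C≡CSiMe3)
Conditions: Mn(OAc)3·2H2O (2.2 equiv), Cu(OAc)2·H2O (1.0 equiv), degassed AcOH, 25–40 °C
Reagents that add atoms: none
Why: Mn(OAc)3 oxidises the enol form of 12 (enolisation is the slow step for an α‑methyl β‑keto ester) to the planar, electrophilic α,α‑dicarbonyl radical at C4, which adds 6‑endo‑trig to C5 of the C5=C10 alkene; the tertiary C10 radical adds 6‑endo‑trig to C9 of the C8=C9 alkene, and the tertiary C8 radical is captured by Cu(OAc)2 as a trivalent alkylcopper species that loses a C17 hydrogen by syn β‑hydride elimination to give the 8(17)‑methylene. The closest known reaction type is the Mn(OAc)3/Cu(OAc)2 oxidative free‑radical polycyclisation of unsaturated α‑alkyl β‑keto esters, a class that includes esters of chiral alcohols. Both closures are 6‑endo‑trig because the ketone carbon C3 lies inside ring A and each attacked alkene carries its methyl on the inner carbon, which disfavours the 5‑exo mode and gives a tertiary radical each time. At C4 the radical reacts from the rotamer about C3–C4 that keeps the ester away from the ketone oxygen (dipoles opposed, no chelation), so that the ester lies syn to C2 and becomes axial (C19 β, cis to C20) while the methyl becomes equatorial. At C5, C10 and C9, chair‑like transition states place the C6 chain equatorial on ring A and, in the chair–chair second closure, make the ring fusion trans with C20 axial and the C11 chain equatorial, as fixed by the E geometry of both alkenes. For the absolute configuration, in the s‑cis ester conformer the phenyl ring of the auxiliary stacks against one face of the radical, so C5 adds to the open face, which corresponds to the (4R) centre drawn in 13. The step needs 6‑endo over 5‑exo closure, oxidation of the C8 radical faster than its 5‑exo‑dig addition to the silylalkyne (the full equivalent of Cu(OAc)2 is there for this), and exocyclic over endocyclic elimination, which the preference of the copper intermediate for the least hindered β‑hydrogen should provide.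

Step 7
Reactants: 13 (1R,2S,5R)-8-phenylmenthyl (4R,5R,9S,10R)-3-oxo-14-(trimethylsilyl)-15,16-dinorlabd-8(17)-en-13-yn-19-oate
Product: 14 C3 p-toluenesulfonylhydrazone of 13
Conditions: TsNHNH2 (1.5 equiv), EtOH, reflux
Reagents that add atoms: p-toluenesulfonyl hydrazide, Cc1ccc(cc1)S(=O)(=O)NN
Why: Hydrazone condensation at the only ketone; the hindered ester, the methylene and the silylalkyne are inert, and the quaternary C4 cannot epimerise.

Step 8
Reactants: 14 C3 p-toluenesulfonylhydrazone of 13
Product: 16 (1R,2S,5R)-8-phenylmenthyl 14-(trimethylsilyl)-15,16-dinorlabd-8(17)-en-13-yn-19-oate, via N-boryl tosylhydrazine 15 (not isolated)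
Conditions: catecholborane (3 equiv), CHCl3, 0 °C to rt; then NaOAc·3H2O, reflux
Reagents that add atoms: none
Why: Catecholborane delivers hydride to C3 of the C=N bond; acetate then triggers loss of sulfinate to the alkyldiazene, which loses N2 and leaves CH2 (tosylhydrazone reduction, a mild relative of the Wolff–Kishner reduction). C4 has no hydrogen, so no alkene can form toward it and no stereocentre is touched.

Step 9
Reactants: 16 (1R,2S,5R)-8-phenylmenthyl 14-(trimethylsilyl)-15,16-dinorlabd-8(17)-en-13-yn-19-oate
Product: 17 (1R,2S,5R)-8-phenylmenthyl 8α,17-epoxy-14-(trimethylsilyl)-15,16-dinorlabd-13-yn-19-oate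
Conditions: mCPBA (1.2 equiv), NaHCO3, CH2Cl2, 0 °C
Reagents that add atoms: 3-chloroperoxybenzoic acid, OOC(=O)c1cccc(Cl)c1
Why: Prilezhaev epoxidation of the only reactive alkene (the silylalkyne is inert). The β face of the exocyclic C8=C17 bond is screened by the syn‑axial C20 methyl, so oxygen is delivered to the α face and C8 is set with the C–O bond equatorial.

Step 10
Reactants: 17 (1R,2S,5R)-8-phenylmenthyl 8α,17-epoxy-14-(trimethylsilyl)-15,16-dinorlabd-13-yn-19-oate
Product: 18 14-(trimethylsilyl)-15,16-dinorlabd-13-yne-8α,19-diol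
Conditions: LiAlH4 (excess), THF, 0 °C to reflux; aq. NaOH work-up
Reagents that add atoms: none
Why: Hydride opens the spiro‑epoxide by SN2 at the primary C17, so the C8–O bond and its configuration are kept (equatorial 8‑OH, axial methyl). The same reagent reduces the hindered ester to the C19 primary alcohol and releases the auxiliary 8 for reuse.

Step 11
Reactants: 18 14-(trimethylsilyl)-15,16-dinorlabd-13-yne-8α,19-diol
Product: 19 15,16-dinorlabd-13-yne-8α,19-diol
Conditions: K2CO3 (cat.), MeOH, rt
Reagents that add atoms: none
Why: Methoxide‑mediated protodesilylation of the alkynylsilane; the alcohols and ring stereocentres are untouched.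

Step 12
Reactants: 19 15,16-dinorlabd-13-yne-8α,19-diol
Product: 20 labda-13(16),14-diene-8α,19-diol
Conditions: ethylene (1 atm), second-generation Grubbs catalyst RuCl2(=CHPh)(H2IMes)(PCy3) (5 mol%), toluene, 80 °C
Reagents that add atoms: ethylene, C=C
Why: Cross enyne metathesis of a terminal alkyne with ethylene: the ruthenium methylidene adds to the alkyne, and the vinylcarbene so formed is methylenated by ethylene to give the 2‑substituted buta‑1,3‑diene. Free hydroxyls are tolerated and ethylene suppresses alkyne oligomerisation.

Step 13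
Reactants: 20 labda-13(16),14-diene-8α,19-diol; 21 (2E)-3-(4-methoxyphenyl)prop-2-enoic acid
Product: 22 8α-hydroxylabda-13(16),14-dien-19-yl (2E)-3-(4-methoxyphenyl)prop-2-enoate [(4S,5R,8R,9R,10S); the target]
Conditions: EDC·HCl (1.5 equiv), DMAP (0.2 equiv), CH2Cl2, 0 °C to rt
Reagents that add atoms: none
Why: Carbodiimide/DMAP (Steglich) esterification: only the primary O19–H is acylated, since the tertiary 8‑OH is too hindered. No acid or heat reaches the diene, and the E alkene of 21 is kept.

## Compound list

1 | (5E)-6,10-dimethylundeca-5,9-dien-2-one | CC(=O)CC/C=C(\C)CCC=C(C)C | starting material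
2 | lithium (5E)-6,10-dimethylundeca-1,5,9-trien-2-olate | [Li+].[O-]C(=C)CC/C=C(\C)CCC=C(C)C | intermediate (not isolated)
3 | diethyl (5E)-6,10-dimethylundeca-1,5,9-trien-2-yl phosphate | C=C(OP(=O)(OCC)OCC)CC/C=C(\C)CCC=C(C)C | intermediate (not isolated)
4 | lithium (5E)-6,10-dimethylundeca-5,9-dien-1-yn-1-ide | [Li+].[C-]#CCC/C=C(\C)CCC=C(C)C | intermediate (not isolated)
5 | [(5E)-6,10-dimethylundeca-5,9-dien-1-yn-1-yl]trimethylsilane | C[Si](C)(C)C#CCC/C=C(\C)CCC=C(C)C | intermediate
6 | (2E,6E)-2,6-dimethyl-11-(trimethylsilyl)undeca-2,6-dien-10-yn-1-ol | C[Si](C)(C)C#CCC/C=C(\C)CC/C=C(\C)CO | intermediate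
7 | [(5E,9E)-11-bromo-6,10-dimethylundeca-5,9-dien-1-yn-1-yl]trimethylsilane | C[Si](C)(C)C#CCC/C=C(\C)CC/C=C(\C)CBr | intermediate
8 | (1R,2S,5R)-5-methyl-2-(2-phenylpropan-2-yl)cyclohexan-1-ol | C[C@@H]1CC[C@H]([C@@H](C1)O)C(C)(C)c1ccccc1 | starting material
9 | ethyl 2-methyl-3-oxobutanoate | CCOC(=O)C(C)C(C)=O | starting material
10 | (1R,2S,5R)-5-methyl-2-(2-phenylpropan-2-yl)cyclohexyl 2-methyl-3-oxobutanoate | CC(=O)C(C)C(=O)O[C@@H]1C[C@H](C)CC[C@H]1C(C)(C)c1ccccc1 | intermediate
11 | sodium lithium dianion of 10 (carbanions at C2 and C4) | [Na+].[Li+].[CH2-]C(=O)[C-](C)C(=O)O[C@@H]1C[C@H](C)CC[C@H]1C(C)(C)c1ccccc1 | intermediate (not isolated)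
12 | 8-phenylmenthyl (6E,10E)-2,6,10-trimethyl-3-oxo-15-(trimethylsilyl)pentadeca-6,10-dien-14-ynoate | C[Si](C)(C)C#CCC/C=C(\C)CC/C=C(\C)CCC(=O)C(C)C(=O)O[C@@H]1C[C@H](C)CC[C@H]1C(C)(C)c1ccccc1 | intermediate
13 | 8-phenylmenthyl (4R,5R,9S,10R)-3-oxo-14-(trimethylsilyl)-15,16-dinorlabd-8(17)-en-13-yn-19-oate | C[Si](C)(C)C#CCC[C@@H]1[C@@]2(C)CCC(=O)[C@](C)(C(=O)O[C@@H]3C[C@H](C)CC[C@H]3C(C)(C)c3ccccc3)[C@@H]2CCC1=C | intermediate
14 | C3 p-toluenesulfonylhydrazone of 13 | C[Si](C)(C)C#CCC[C@@H]1[C@@]2(C)CCC(=NNS(=O)(=O)c3ccc(C)cc3)[C@](C)(C(=O)O[C@@H]3C[C@H](C)CC[C@H]3C(C)(C)c3ccccc3)[C@@H]2CCC1=C | intermediate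
15 | N-(1,3,2-benzodioxaborol-2-yl) C3 tosylhydrazine from 14 (C3 configuration not defined) | C[Si](C)(C)C#CCC[C@@H]1[C@@]2(C)CCC(N(NS(=O)(=O)c3ccc(C)cc3)B3Oc4ccccc4O3)[C@](C)(C(=O)O[C@@H]3C[C@H](C)CC[C@H]3C(C)(C)c3ccccc3)[C@@H]2CCC1=C | intermediate (not isolated)
16 | 8-phenylmenthyl 14-(trimethylsilyl)-15,16-dinorlabd-8(17)-en-13-yn-19-oate | C[Si](C)(C)C#CCC[C@@H]1[C@@]2(C)CCC[C@](C)(C(=O)O[C@@H]3C[C@H](C)CC[C@H]3C(C)(C)c3ccccc3)[C@@H]2CCC1=C | intermediate
17 | 8-phenylmenthyl 8α,17-epoxy-14-(trimethylsilyl)-15,16-dinorlabd-13-yn-19-oate | C[Si](C)(C)C#CCC[C@@H]1[C@@]2(C)CCC[C@](C)(C(=O)O[C@@H]3C[C@H](C)CC[C@H]3C(C)(C)c3ccccc3)[C@@H]2CC[C@@]1(C3)O3 | intermediate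
18 | 14-(trimethylsilyl)-15,16-dinorlabd-13-yne-8α,19-diol | C[Si](C)(C)C#CCC[C@@H]1[C@@]2(C)CCC[C@](C)(CO)[C@@H]2CC[C@@]1(C)O | intermediate
19 | 15,16-dinorlabd-13-yne-8α,19-diol | C#CCC[C@@H]1[C@@]2(C)CCC[C@](C)(CO)[C@@H]2CC[C@@]1(C)O | intermediate
20 | labda-13(16),14-diene-8α,19-diol | C=CC(=C)CC[C@@H]1[C@@]2(C)CCC[C@](C)(CO)[C@@H]2CC[C@@]1(C)O | intermediate
21 | (2E)-3-(4-methoxyphenyl)prop-2-enoic acid | COc1ccc(/C=C/C(=O)O)cc1 | starting material
22 | 8α-hydroxylabda-13(16),14-dien-19-yl (2E)-3-(4-methoxyphenyl)prop-2-enoate | C=CC(=C)CC[C@@H]1[C@@]2(C)CCC[C@](C)(COC(=O)/C=C/c3ccc(OC)cc3)[C@@H]2CC[C@@]1(C)O | target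

## Step count and least certain steps

Total step count: 13. Longest linear sequence: 12 (steps 1–3 and 5–13, from 1); step 4 is a one‑step side branch.

Step 6 (key step). The outcome most likely to go wrong is leakage of the C8 radical into a 5‑exo‑dig addition to the silylalkyne before divalent copper oxidises it. An incomplete facial bias from the auxiliary is also possible, but this costs material only, because the two series stay diastereomeric and separable while the auxiliary is attached. The fallback builds the acetylene after the rings, so that no π bond is within reach of the C8 radical. It sets out from 1. Ketalisation (ethylene glycol, pyridinium tosylate, benzene, reflux with water removal) gives the geranylacetone dioxolane F1. The same allylic oxidation as in step 2 gives the allylic alcohol F2, and MsCl/Et3N then LiBr gives the allylic bromide F3. Alkylation of dianion 11 gives the open‑chain keto ester F4. The Mn(OAc)3/Cu(OAc)2 bicyclisation, run in ethanol to spare the ketal, gives the bicyclic keto ester ketal F5. TsNHNH2 gives its tosylhydrazone F6, and catecholborane then NaOAc·3H2O gives the deoxygenated ketal ester F7. Pyridinium tosylate in wet acetone releases the methyl ketone F8. The sequence of step 1 (LiN(i-Pr)2, ClP(O)(OEt)2, LiN(i-Pr)2, Me3SiCl) then converts the methyl ketone into the silylalkyne; the ester has no α‑hydrogen. The route is rejoined at 16.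

Step 8. The hindered C=N bond next to the quaternary C4 may take up hydride slowly, and base‑induced loss of sulfinate may then divert the hydrazone to the ring A alkene (Bamford–Stevens‑type elimination). The fallback is a radical deoxygenation that sets out from 13. NaBH4 (MeOH, 0 °C) gives the 3β‑alcohol F9. 1,1'-Thiocarbonyldiimidazole (DMAP, toluene, 80 °C) gives the imidazolyl thiocarbonyl derivative F10. Bu3SnH with AIBN (toluene, 110 °C; Barton–McCombie deoxygenation) removes the oxygen, and the route is rejoined at 16.

Step 2. Site selection between the two trisubstituted alkenes may be poor, and over‑oxidation may occur, because the inner alkene is not deactivated. The fallback oxidises the terminus through an epoxide and sets out from 5. N‑Bromosuccinimide in aqueous THF (0 °C) gives the terminal bromohydrin F11. NaH (THF) closes it to the terminal epoxide F12. Al(Oi‑Pr)3 (toluene, reflux) isomerises this to the secondary allylic alcohol with a 1,1‑disubstituted alkene F13. PBr3 (Et2O, 0 °C) brominates with allylic transposition to the E primary bromide, and the route is rejoined at 7.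

Step 9. Facial selection in the epoxidation may be incomplete, and attack on the β face would lead to the C8 epimer after step 10. The fallback uses a bulkier oxidant and sets out from 16. OsO4 (cat.) with N‑methylmorpholine N‑oxide (acetone/water) gives the 8α,17‑diol F14. TsCl in pyridine gives the primary tosylate F15. LiAlH4 (THF, reflux) closes the alkoxide onto C17 to give epoxide 17 in the flask, opens it at C17 and reduces the ester, and the route is rejoined at 18.

## Further compounds

F1 | step 6 | 2-[(3E)-4,8-dimethylnona-3,7-dien-1-yl]-2-methyl-1,3-dioxolane | CC1(CC/C=C(\C)CCC=C(C)C)OCCO1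
F2 | step 6 | (2E,6E)-2,6-dimethyl-9-(2-methyl-1,3-dioxolan-2-yl)nona-2,6-dien-1-ol | CC1(CC/C=C(\C)CC/C=C(\C)CO)OCCO1
F3 | step 6 | 2-[(3E,7E)-9-bromo-4,8-dimethylnona-3,7-dien-1-yl]-2-methyl-1,3-dioxolane | CC1(CC/C=C(\C)CC/C=C(\C)CBr)OCCO1
F4 | step 6 | 8-phenylmenthyl (6E,10E)-2,6,10-trimethyl-13-(2-methyl-1,3-dioxolan-2-yl)-3-oxotrideca-6,10-dienoate | CC1(CC/C=C(\C)CC/C=C(\C)CCC(=O)C(C)C(=O)O[C@@H]2C[C@H](C)CC[C@H]2C(C)(C)c2ccccc2)OCCO1
F5 | step 6 | 8-phenylmenthyl 13,13-ethylenedioxy-3-oxo-15,16-dinorlabd-8(17)-en-19-oate | CC1(CC[C@@H]2[C@@]3(C)CCC(=O)[C@](C)(C(=O)O[C@@H]4C[C@H](C)CC[C@H]4C(C)(C)c4ccccc4)[C@@H]3CCC2=C)OCCO1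
F6 | step 6 | C3 p-toluenesulfonylhydrazone of F5 | CC1(CC[C@@H]2[C@@]3(C)CCC(=NNS(=O)(=O)c4ccc(C)cc4)[C@](C)(C(=O)O[C@@H]4C[C@H](C)CC[C@H]4C(C)(C)c4ccccc4)[C@@H]3CCC2=C)OCCO1
F7 | step 6 | 8-phenylmenthyl 13,13-ethylenedioxy-15,16-dinorlabd-8(17)-en-19-oate | CC1(CC[C@@H]2[C@@]3(C)CCC[C@](C)(C(=O)O[C@@H]4C[C@H](C)CC[C@H]4C(C)(C)c4ccccc4)[C@@H]3CCC2=C)OCCO1
F8 | step 6 | 8-phenylmenthyl 13-oxo-15,16-dinorlabd-8(17)-en-19-oate | CC(=O)CC[C@@H]1[C@@]2(C)CCC[C@](C)(C(=O)O[C@@H]3C[C@H](C)CC[C@H]3C(C)(C)c3ccccc3)[C@@H]2CCC1=C
F9 | step 8 | 8-phenylmenthyl 3β-hydroxy-14-(trimethylsilyl)-15,16-dinorlabd-8(17)-en-13-yn-19-oate | C[Si](C)(C)C#CCC[C@@H]1[C@@]2(C)CC[C@H](O)[C@](C)(C(=O)O[C@@H]3C[C@H](C)CC[C@H]3C(C)(C)c3ccccc3)[C@@H]2CCC1=C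
F10 | step 8 | 3-O-(imidazol-1-ylcarbonothioyl) derivative of F9 | C[Si](C)(C)C#CCC[C@@H]1[C@@]2(C)CC[C@H](OC(=S)n3ccnc3)[C@](C)(C(=O)O[C@@H]3C[C@H](C)CC[C@H]3C(C)(C)c3ccccc3)[C@@H]2CCC1=C
F11 | step 2 | (6E)-3-bromo-2,6-dimethyl-11-(trimethylsilyl)undec-6-en-10-yn-2-ol | C[Si](C)(C)C#CCC/C=C(\C)CCC(Br)C(C)(C)O
F12 | step 2 | [(5E)-8-(3,3-dimethyloxiran-2-yl)-6-methyloct-5-en-1-yn-1-yl]trimethylsilane | C[Si](C)(C)C#CCC/C=C(\C)CCC1OC1(C)C
F13 | step 2 | (6E)-2,6-dimethyl-11-(trimethylsilyl)undeca-1,6-dien-10-yn-3-ol | C[Si](C)(C)C#CCC/C=C(\C)CCC(O)C(C)=C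
F14 | step 9 | 8-phenylmenthyl 8α,17-dihydroxy-14-(trimethylsilyl)-15,16-dinorlabd-13-yn-19-oate | C[Si](C)(C)C#CCC[C@@H]1[C@@]2(C)CCC[C@](C)(C(=O)O[C@@H]3C[C@H](C)CC[C@H]3C(C)(C)c3ccccc3)[C@@H]2CC[C@@]1(CO)O
F15 | step 9 | 17-O-p-toluenesulfonate of F14 | C[Si](C)(C)C#CCC[C@@H]1[C@@]2(C)CCC[C@](C)(C(=O)O[C@@H]3C[C@H](C)CC[C@H]3C(C)(C)c3ccccc3)[C@@H]2CC[C@@]1(COS(=O)(=O)c3ccc(C)cc3)O
A1 | alternative 1 | (+)-sclareolide | O=C3C[C@@H]1[C@@]2(C)CCCC(C)(C)[C@@H]2CC[C@@]1(C)O3
A2 | alternative 1 | 19-hydroxysclareolide | O=C3C[C@@H]1[C@@]2(C)CCC[C@](C)(CO)[C@@H]2CC[C@@]1(C)O3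
A3 | alternative 2 | 2-[(benzyloxy)methyl]-2-methyl-3-[(3E,7E)-3,7-dimethyl-12-(trimethylsilyl)dodeca-3,7-dien-11-yn-1-yl]oxirane (benzyloxymethyl cis to the chain) | C[Si](C)(C)C#CCC/C=C(\C)CC/C=C(\C)CC[C@@H]1O[C@]1(C)COCc1ccccc1
A4 | alternative 2 | 19-benzyloxy-14-(trimethylsilyl)-15,16-dinorlabd-8(17)-en-13-yn-3β-ol | C[Si](C)(C)C#CCC[C@@H]1[C@@]2(C)CC[C@H](O)[C@](C)(COCc3ccccc3)[C@@H]2CCC1=C
A5 | alternative 3 | open-chain triene: methyl (Z)-2-methylalk-2-enoate dienophile (C4=C5), triethylsilyl ether at C8, silylbutynyl chain and (E)-penta-2,4-dien-2-yl diene on C9 | C[Si](C)(C)C#CCC[C@@H]([C@](C)(O[Si](CC)(CC)CC)CC/C=C(/C)C(=O)OC)/C(C)=C/C=C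
A6 | alternative 3 | methyl 8α-(triethylsilyloxy)-14-(trimethylsilyl)-15,16-dinorlabd-1-en-13-yn-19-oate | C[Si](C)(C)C#CCC[C@@H]1[C@@]2(C)C=CC[C@](C)(C(=O)OC)[C@@H]2CC[C@@]1(C)O[Si](CC)(CC)CC
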